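A direct plan would carry ring A through from resorcinol A1: acetal protection, lithiation between the oxygens, hydroxyethylation and O-carbamoylation would give 2-[2,6-bis(methoxymethoxy)phenyl]ethyl N,N-diisopropylcarbamate A2.
Sparteine-mediated lithiation of A2, exchange to zinc and Pd(OAc)2-catalysed coupling with 6-methylhepta-1,5-dien-2-yl triflate A3 would set the carbinol centre, and reductive removal of the carbamate would give alcohol A4.
Ortho-lithiation and acetylation of A4, aldol condensation with the ring B aldehyde (chalcone A5) and acidic removal of the two acetals would finish.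
Weakest would be the coupling that makes the stereocentre: it would join an α-oxyalkylzinc to an alkenyl triflate without close precedent, after a deprotonation that the two ring acetals could divert to the arene.
Next, the ring acylation would expose the complete side chain of A4, as its alkoxide, to excess nBuLi for the gain of one acetyl group.
Last, the acidic deprotection would put an ionisable allylic carbinol beside a free ortho-phenol, and a 2′-hydroxychalcone, under conditions that close dihydrobenzofurans, chromans and flavanones.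
Carbamate and acetal traffic would take half of the steps without adding skeleton.

Plan of the new route
Ring A (C1′ carries the enone carbonyl, C2′ and C4′ the hydroxyls, C3′ the side chain) is cut at C1′–C2′ and C5′–C6′: C2′–C5′ become a 1,3-dioxygenated diene, C6′–C1′ the alkyne of an ethynyl ketone that already holds the cinnamoyl unit and ring B.
Enabling feature: the carbinol oxygen stands 1,4 to C2′, so C2′ with its oxygen, C3′, the benzylic CH2 and the carbinol CH–O are the ring atoms and carbonyl oxygen of a γ-butyrolactone, and C4′(–O)–C5′ is an acetyl group on its α-carbon; the 2′-OH and the side-chain OH are the two oxygens of one lactone carboxyl.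
Order of rings: ring B is bought, the lactone (a five-membered ring absent from the target) carries the stereocentre through fragment 1, and ring A is made last by [4+2] cycloaddition and ring-opening aromatisation, which also frees the carbinol.
The stereocentre comes from (2R)-5-oxotetrahydrofuran-2-carboxylic acid and is never a reaction centre, so no asymmetric coupling is needed; the arene is born fully substituted, so no ring metalation or acylation occurs; only silyl groups are used and fluoride removes them in the ring-forming step, so no acid meets the finished side chain.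

Key step: step 10

Remark: compounds 1 (the D-glutamic acid-derived lactone acid), 3, 7, 13, 14 and 16 (as a THF solution) are taken as commercial.

Step 1
Reactants: 1 (2R)-5-oxotetrahydrofuran-2-carboxylic acid
Product: 2 (2R)-5-oxotetrahydrofuran-2-carbonyl chloride
Conditions: (COCl)2 (1.3 equiv), DMF (cat.), CH2Cl2, 0 °C → rt, 3 h; evaporate
Reagents that add atoms: oxalyl chloride, O=C(Cl)C(Cl)=O
Why: Acid chloride formation through the chloroiminium salt made from DMF and oxalyl chloride is neutral and leaves the lactone and the adjacent stereocentre alone.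

Step 2
Reactants: 2 (2R)-5-oxotetrahydrofuran-2-carbonyl chloride; 3 5-bromo-2-methylpent-2-ene
Product: 5 (5R)-5-(5-methylhex-4-enoyl)dihydrofuran-2(3H)-one, via (4-methylpent-3-en-1-yl)magnesium bromide 4 (not isolated)
Conditions: 3 (1.05 equiv), Mg, THF, rt → 40 °C; solution of 4 added to 2, CuI (10 mol%), THF, −78 °C, 1 h; aq. NH4Cl
Reagents that add atoms: none
Why: Copper-catalysed acylation of a Grignard reagent by an acid chloride (ketone synthesis) is far faster at −78 °C than attack on the lactone or on the ketone formed, and the stereocentre is only a spectator α to the new carbonyl, so cold and short handling should keep it intact.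

Step 3
Reactants: 5 (5R)-5-(5-methylhex-4-enoyl)dihydrofuran-2(3H)-one
Product: 6 (5R)-5-(6-methylhepta-1,5-dien-2-yl)dihydrofuran-2(3H)-one
Conditions: Zn, CH2Br2, TiCl4 (reagent preformed in THF, −40 → 5 °C, 3 d; 3 equiv), CH2Cl2, 0 °C → rt, 2 h; aq. NaHCO3
Reagents that add atoms: dibromomethane, BrCBr
Why: Takai–Lombardo methylenation: the non-basic zinc–titanium methylene reagent converts ketones but not lactones into 1,1-disubstituted alkenes and does not enolise the α-oxygenated ketone, so the (R) centre, now allylic, should be kept.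

Step 4
Reactants: 6 (5R)-5-(6-methylhepta-1,5-dien-2-yl)dihydrofuran-2(3H)-one; 7 N-methoxy-N-methylacetamide
Product: 9 (5R)-3-acetyl-5-(6-methylhepta-1,5-dien-2-yl)dihydrofuran-2(3H)-one, via lactone lithium enolate 8 (not isolated)
Conditions: LiN(SiMe3)2 (2.2 equiv), THF, −78 °C, 45 min; 7 (1.2 equiv), −78 → 0 °C, 2 h; aq. NH4Cl
Reagents that add atoms: none
Why: Crossed Claisen condensation: the lactone enolate is C-acylated by the Weinreb amide, whose chelated tetrahedral adduct releases the ketone only on work-up while the extra base covers the acidic β-dicarbonyl product; the new C3 centre (epimers and enol) is of no consequence because it becomes trigonal in the next step.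

Step 5
Reactants: 9 (5R)-3-acetyl-5-(6-methylhepta-1,5-dien-2-yl)dihydrofuran-2(3H)-one
Product: 10 (5R)-5-(6-methylhepta-1,5-dien-2-yl)-3-[1-(trimethylsilyloxy)ethylidene]dihydrofuran-2(3H)-one
Conditions: Me3SiCl (1.5 equiv), Et3N (1.6 equiv), toluene, rt, 16 h; pentane, filter, concentrate
Reagents that add atoms: chlorotrimethylsilane, C[Si](C)(C)Cl
Why: O-Silylation of the enolised β-keto lactone with a chlorosilane and a tertiary amine (silyl enol ether formation); the E/Z ratio of the ethylidene unit does not matter, and the regioisomeric monosilyl derivative would lead to the same diene.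

Step 6
Reactants: 10 (5R)-5-(6-methylhepta-1,5-dien-2-yl)-3-[1-(trimethylsilyloxy)ethylidene]dihydrofuran-2(3H)-one
Product: 12 (5R)-5-(6-methylhepta-1,5-dien-2-yl)-2-(trimethylsilyloxy)-3-[1-(trimethylsilyloxy)ethenyl]-4,5-dihydrofuran, via lithium dienolate 11 (not isolated)
Conditions: LiN(iPr)2 (1.15 equiv), THF, −78 °C, 1 h; Me3SiCl (1.3 equiv), −78 → 0 °C; evaporate, pentane, filter under argon; used crude, kept below 20 °C
Reagents that add atoms: chlorotrimethylsilane, C[Si](C)(C)Cl
Why: Deprotonation of the methyl group of the vinylogous ester and O-silylation of the extended enolate at the lactone oxygen is the standard second stage in the preparation of 1-alkoxy-1,3-bis(silyloxy)dienes from β-keto esters; the allylic C–H at C5 is far less acidic, so the stereocentre is kept.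

Step 7
Reactants: 13 4-(tert-butyldimethylsilyloxy)benzaldehyde; 14 (triphenylphosphoranylidene)acetaldehyde
Product: 15 (2E)-3-[4-(tert-butyldimethylsilyloxy)phenyl]prop-2-enal
Conditions: 14 (1.1 equiv), toluene, 80 °C, 16 h
Reagents that add atoms: none
Why: Wittig olefination with the formyl-stabilised ylide gives the E-cinnamaldehyde, the small excess of ylide limiting a second homologation, and the aryl silyl ether is inert in neutral toluene.

Step 8
Reactants: 15 (2E)-3-[4-(tert-butyldimethylsilyloxy)phenyl]prop-2-enal; 16 ethynylmagnesium bromide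
Product: 17 (1E)-1-[4-(tert-butyldimethylsilyloxy)phenyl]pent-1-en-4-yn-3-ol (racemic)
Conditions: 16 (0.5 M in THF, 1.3 equiv), THF, −78 → 0 °C, 1 h; aq. NH4Cl
Reagents that add atoms: none
Why: 1,2-Addition of the alkynyl Grignard reagent to the enal is fast at low temperature and gives a carbinol whose stereocentre is removed in the next step.

Step 9
Reactants: 17 (1E)-1-[4-(tert-butyldimethylsilyloxy)phenyl]pent-1-en-4-yn-3-ol
Product: 18 (1E)-1-[4-(tert-butyldimethylsilyloxy)phenyl]pent-1-en-4-yn-3-one
Conditions: MnO2 (activated, 15 equiv), CH2Cl2, rt, 2 h; filter (Celite); used at once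
Reagents that add atoms: none
Why: MnO2 oxidation of an alcohol that is both allylic and propargylic is fast and neutral and leaves the alkyne, the E-alkene and the silyl ether alone.

Step 10
Reactants: 12 (5R)-5-(6-methylhepta-1,5-dien-2-yl)-2-(trimethylsilyloxy)-3-[1-(trimethylsilyloxy)ethenyl]-4,5-dihydrofuran; 18 (1E)-1-[4-(tert-butyldimethylsilyloxy)phenyl]pent-1-en-4-yn-3-one
Product: 21 (2E)-1-{2,4-dihydroxy-3-[(2R)-2-hydroxy-7-methyl-3-methylideneoct-6-en-1-yl]phenyl}-3-(4-hydroxyphenyl)prop-2-en-1-one, via silyl ketal cycloadduct 19 (not isolated), via ring-opened dienone 20 (not isolated)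
Conditions: 12 (1.3 equiv), toluene, 0 °C → rt, 12 h; then Bu4NF (1 M in THF, 5 equiv), −20 → 0 °C, 30 min; aq. NH4Cl
Reagents that add atoms: none
Why: Proposed new method: diene 12, a cyclic ketene silyl acetal conjugated with a silyl enol ether, should add to the terminal ynone of 18 in an asynchronous normal-demand Diels–Alder reaction (the exocyclic CH2 of the diene bonds first to the unsubstituted alkyne carbon, the acetal carbon then to the acyl-bearing alkyne carbon), which closes ring A as a six-membered carbocycle by intermolecular [4+2] cycloaddition and gives the 1,4-cyclohexadiene silyl ketal 19. Fluoride then cleaves the Si–O bonds, the ketal oxyanion collapses to a ketone and expels the tethered alkoxide (the former lactone C–O bond, so the five-membered ring opens and the carbinol is freed), and dienone 20 tautomerises irreversibly to the resorcinol. The closest known reaction type is the Diels–Alder reaction and aromatisation of open-chain 1-alkoxy-1,3-bis(trimethylsilyloxy)buta-1,3-dienes with alkynoates, alkynones and quinones, in which the 1-alkoxy group leaves as the alcohol and the 1-silyloxy oxygen becomes the phenol; here that alkoxy group is the ring oxygen of a lactone, which has not been shown. The step needs regioselectivity, site selectivity and the ring-opening mode of aromatisation: the first follows from the matched polarisation of the partners (most nucleophilic diene terminus to the β-carbon of the ynone), which puts the acyl group next to the new hydroxyl and the side chain between the two oxygens; the second from the far higher dienophilicity of an unsubstituted alkynyl ketone over the aryl-substituted enone double bond; the third from basic desilylation, under which the ketal can open to the ketone but cannot lose hydroxide or silanolate to give the 2,3-dihydrobenzofuran. The only new stereocentre, the ketal carbon of 19, is formed without control and is destroyed on aromatisation, while the carbinol centre takes no part and keeps its (R) configuration and the E double bond is not touched.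

Compound list
1 | (2R)-5-oxotetrahydrofuran-2-carboxylic acid | O=C(O)[C@H]1CCC(=O)O1 | starting material
2 | (2R)-5-oxotetrahydrofuran-2-carbonyl chloride | O=C(Cl)[C@H]1CCC(=O)O1 | intermediate
3 | 5-bromo-2-methylpent-2-ene | CC(C)=CCCBr | starting material
4 | (4-methylpent-3-en-1-yl)magnesium bromide | CC(C)=CCC[Mg]Br | intermediate
5 | (5R)-5-(5-methylhex-4-enoyl)dihydrofuran-2(3H)-one | CC(C)=CCCC(=O)[C@H]1CCC(=O)O1 | intermediate
6 | (5R)-5-(6-methylhepta-1,5-dien-2-yl)dihydrofuran-2(3H)-one | C=C(CCC=C(C)C)[C@H]1CCC(=O)O1 | intermediate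
7 | N-methoxy-N-methylacetamide | CON(C)C(C)=O | starting material
8 | lithium (5R)-5-(6-methylhepta-1,5-dien-2-yl)-4,5-dihydrofuran-2-olate | C=C(CCC=C(C)C)[C@H]1CC=C(O[Li])O1 | intermediate
9 | (5R)-3-acetyl-5-(6-methylhepta-1,5-dien-2-yl)dihydrofuran-2(3H)-one (C3 epimers and enol) | C=C(CCC=C(C)C)[C@H]1CC(C(C)=O)C(=O)O1 | intermediate
10 | (5R)-5-(6-methylhepta-1,5-dien-2-yl)-3-[1-(trimethylsilyloxy)ethylidene]dihydrofuran-2(3H)-one (E/Z mixture) | C=C(CCC=C(C)C)[C@H]1CC(=C(C)O[Si](C)(C)C)C(=O)O1 | intermediate
11 | lithium (5R)-5-(6-methylhepta-1,5-dien-2-yl)-3-[1-(trimethylsilyloxy)ethenyl]-4,5-dihydrofuran-2-olate | C=C(CCC=C(C)C)[C@H]1CC(C(=C)O[Si](C)(C)C)=C(O[Li])O1 | intermediate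
12 | (5R)-5-(6-methylhepta-1,5-dien-2-yl)-2-(trimethylsilyloxy)-3-[1-(trimethylsilyloxy)ethenyl]-4,5-dihydrofuran | C=C(CCC=C(C)C)[C@H]1CC(C(=C)O[Si](C)(C)C)=C(O[Si](C)(C)C)O1 | intermediate
13 | 4-(tert-butyldimethylsilyloxy)benzaldehyde | O=Cc1ccc(O[Si](C)(C)C(C)(C)C)cc1 | starting material
14 | (triphenylphosphoranylidene)acetaldehyde | O=CC=P(c1ccccc1)(c1ccccc1)c1ccccc1 | starting material
15 | (2E)-3-[4-(tert-butyldimethylsilyloxy)phenyl]prop-2-enal | O=C/C=C/c1ccc(O[Si](C)(C)C(C)(C)C)cc1 | intermediate
16 | ethynylmagnesium bromide | C#C[Mg]Br | starting material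
17 | (1E)-1-[4-(tert-butyldimethylsilyloxy)phenyl]pent-1-en-4-yn-3-ol (racemic) | C#CC(O)/C=C/c1ccc(O[Si](C)(C)C(C)(C)C)cc1 | intermediate
18 | (1E)-1-[4-(tert-butyldimethylsilyloxy)phenyl]pent-1-en-4-yn-3-one | C#CC(=O)/C=C/c1ccc(O[Si](C)(C)C(C)(C)C)cc1 | intermediate
19 | (2E)-3-[4-(tert-butyldimethylsilyloxy)phenyl]-1-[(2R)-2-(6-methylhepta-1,5-dien-2-yl)-4,7a-bis(trimethylsilyloxy)-2,3,5,7a-tetrahydro-1-benzofuran-7-yl]prop-2-en-1-one (both C7a epimers) | C=C(CCC=C(C)C)[C@H]1CC2=C(O[Si](C)(C)C)CC=C(C(=O)/C=C/c3ccc(O[Si](C)(C)C(C)(C)C)cc3)C2(O[Si](C)(C)C)O1 | intermediate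
20 | 3-hydroxy-2-[(2R)-2-hydroxy-7-methyl-3-methylideneoct-6-en-1-yl]-6-[(2E)-3-(4-hydroxyphenyl)prop-2-enoyl]cyclohexa-2,5-dien-1-one | C=C(CCC=C(C)C)[C@H](O)CC1=C(O)CC=C(C(=O)/C=C/c2ccc(O)cc2)C1=O | intermediate
21 | (2E)-1-{2,4-dihydroxy-3-[(2R)-2-hydroxy-7-methyl-3-methylideneoct-6-en-1-yl]phenyl}-3-(4-hydroxyphenyl)prop-2-en-1-one | C=C(CCC=C(C)C)[C@H](O)Cc1c(O)ccc(C(=O)/C=C/c2ccc(O)cc2)c1O | target

Total step count: 10. Longest linear sequence: 7 steps (steps 1–6 and 10); the dienophile takes steps 7–9.

Steps most likely to fail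

Step 10 (ring-forming cycloaddition and aromatisation). The cycloadduct may aromatise by loss of silanol, which would leave the oxygen ring closed as a dihydrobenzofuran. The ynone may be consumed by conjugate addition without ring closure or by polymerisation. The diene may undergo a ring-contracting Ireland–Claisen-type [3,3] shift if it is warmed. The fallback uses the known open-chain diene class with methanol as the leaving group; it sets out from lactone 6 and comes back at target 21. Lactone 6 would be opened with KOH in aqueous methanol to potassium (4R)-4-hydroxy-9-methyl-5-methylidenedec-8-enoate F1, which would be alkylated at the carboxylate (MeI, DMF) to methyl (4R)-4-hydroxy-9-methyl-5-methylidenedec-8-enoate F2 and silylated at once (tBuMe2SiCl, imidazole) to methyl (4R)-4-(tert-butyldimethylsilyloxy)-9-methyl-5-methylidenedec-8-enoate F3. Acetylation of its lithium enolate with 7 (LiN(iPr)2, THF, −78 °C) would give methyl (4R)-2-acetyl-4-(tert-butyldimethylsilyloxy)-9-methyl-5-methylidenedec-8-enoate F4. Me3SiCl/Et3N would give methyl (4R)-4-(tert-butyldimethylsilyloxy)-9-methyl-5-methylidene-2-[1-(trimethylsilyloxy)ethylidene]dec-8-enoate F5, and LiN(iPr)2/Me3SiCl would give the 1-methoxy-1,3-bis(trimethylsilyloxy)buta-1,3-diene carrying the (2R)-2-(tert-butyldimethylsilyloxy)-7-methyl-3-methylideneoct-6-en-1-yl group at C2 F6. Cycloaddition of this diene with 18 (toluene, rt) would give (2E)-3-[4-(tert-butyldimethylsilyloxy)phenyl]-1-{5-[(2R)-2-(tert-butyldimethylsilyloxy)-7-methyl-3-methylideneoct-6-en-1-yl]-6-methoxy-4,6-bis(trimethylsilyloxy)cyclohexa-1,4-dien-1-yl}prop-2-en-1-one F7, which on treatment with Bu4NF would lose methanol and all silyl groups and aromatise to 21.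

Step 4 (C-acetylation of the lactone). Proton transfer from the acidic product to unreacted enolate, O-acylation, or self-condensation of the lactone may undercut the C-acylation. The fallback replaces the Claisen condensation by aldol addition and oxidation; it sets out from 6 and comes back at 9. The lithium enolate of 6 (LiN(iPr)2, THF, −78 °C) would be added to acetaldehyde to give (5R)-3-(1-hydroxyethyl)-5-(6-methylhepta-1,5-dien-2-yl)dihydrofuran-2(3H)-one F8 as a diastereomer mixture, and Dess–Martin oxidation (CH2Cl2, NaHCO3) would give 9.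

Step 3 (methylenation beside the stereocentre). Enolisation of the α-acyloxy ketone may erode the enantiomeric purity, zinc may cleave the C–O bond next to the ketone reductively, and the allylic lactone formed may ionise under Lewis acid. The fallback is a Peterson olefination by addition and elimination; it sets out from 5 and comes back at 6. Me3SiCH2MgCl/CeCl3 (THF, −78 °C) would add to the ketone only and give (5R)-5-[2-hydroxy-6-methyl-1-(trimethylsilyl)hept-5-en-2-yl]dihydrofuran-2(3H)-one F9. KH (THF, 0 °C) would then eliminate silanolate to give 6; any lactone opened by the silanolate would close again on acidification.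

Further compounds
F1 | step 10 | potassium (4R)-4-hydroxy-9-methyl-5-methylidenedec-8-enoate | C=C(CCC=C(C)C)[C@H](O)CCC(=O)[O-].[K+]
F2 | step 10 | methyl (4R)-4-hydroxy-9-methyl-5-methylidenedec-8-enoate | C=C(CCC=C(C)C)[C@H](O)CCC(=O)OC
F3 | step 10 | methyl (4R)-4-(tert-butyldimethylsilyloxy)-9-methyl-5-methylidenedec-8-enoate | C=C(CCC=C(C)C)[C@H](O[Si](C)(C)C(C)(C)C)CCC(=O)OC
F4 | step 10 | methyl (4R)-2-acetyl-4-(tert-butyldimethylsilyloxy)-9-methyl-5-methylidenedec-8-enoate | C=C(CCC=C(C)C)[C@H](O[Si](C)(C)C(C)(C)C)CC(C(C)=O)C(=O)OC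
F5 | step 10 | methyl (4R)-4-(tert-butyldimethylsilyloxy)-9-methyl-5-methylidene-2-[1-(trimethylsilyloxy)ethylidene]dec-8-enoate | C=C(CCC=C(C)C)[C@H](O[Si](C)(C)C(C)(C)C)CC(=C(C)O[Si](C)(C)C)C(=O)OC
F6 | step 10 | 1-methoxy-1,3-bis(trimethylsilyloxy)buta-1,3-diene carrying the (2R)-2-(tert-butyldimethylsilyloxy)-7-methyl-3-methylideneoct-6-en-1-yl group at C2 | C=C(CCC=C(C)C)[C@H](O[Si](C)(C)C(C)(C)C)CC(C(=C)O[Si](C)(C)C)=C(OC)O[Si](C)(C)C
F7 | step 10 | (2E)-3-[4-(tert-butyldimethylsilyloxy)phenyl]-1-{5-[(2R)-2-(tert-butyldimethylsilyloxy)-7-methyl-3-methylideneoct-6-en-1-yl]-6-methoxy-4,6-bis(trimethylsilyloxy)cyclohexa-1,4-dien-1-yl}prop-2-en-1-one | C=C(CCC=C(C)C)[C@H](O[Si](C)(C)C(C)(C)C)CC1=C(O[Si](C)(C)C)CC=C(C(=O)/C=C/c2ccc(O[Si](C)(C)C(C)(C)C)cc2)C1(OC)O[Si](C)(C)C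
F8 | step 4 | (5R)-3-(1-hydroxyethyl)-5-(6-methylhepta-1,5-dien-2-yl)dihydrofuran-2(3H)-one | C=C(CCC=C(C)C)[C@H]1CC(C(C)O)C(=O)O1
F9 | step 3 | (5R)-5-[2-hydroxy-6-methyl-1-(trimethylsilyl)hept-5-en-2-yl]dihydrofuran-2(3H)-one | CC(C)=CCCC(O)(C[Si](C)(C)C)[C@H]1CCC(=O)O1
A1 | direct plan | resorcinol (benzene-1,3-diol) | Oc1cccc(O)c1
A2 | direct plan | 2-[2,6-bis(methoxymethoxy)phenyl]ethyl N,N-diisopropylcarbamate | CC(C)N(C(C)C)C(=O)OCCc1c(OCOC)cccc1OCOC
A3 | direct plan | 6-methylhepta-1,5-dien-2-yl trifluoromethanesulfonate | C=C(CCC=C(C)C)OS(=O)(=O)C(F)(F)F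
A4 | direct plan | (2R)-1-[2,6-bis(methoxymethoxy)phenyl]-7-methyl-3-methylideneoct-6-en-2-ol | C=C(CCC=C(C)C)[C@H](O)Cc1c(OCOC)cccc1OCOC
A5 | direct plan | (2E)-1-{3-[(2R)-2-hydroxy-7-methyl-3-methylideneoct-6-en-1-yl]-2,4-bis(methoxymethoxy)phenyl}-3-(4-hydroxyphenyl)prop-2-en-1-one | C=C(CCC=C(C)C)[C@H](O)Cc1c(OCOC)ccc(C(=O)/C=C/c2ccc(O)cc2)c1OCOC
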